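**Retrosynthetic overview**
- Feature: C1' is a methine bonded to three carbons: C5 of the nine-membered caryophyllane ring, the isobutyryl carbonyl C2' and the alpha carbon (Cα) of the tetramethylcyclohexanetrione ring. It sits in a dihydropyran whose only other new bond is O–C4, to a tertiary carbon.
- Last ring: the O–C4 bond of the dihydropyran is opened to an enol trione that carries a C4=C14 methylene.
- Key disconnection: C1' goes back to an aldehyde carbon by cutting C1'–C2' (acyl anion of isobutyraldehyde) and C1'=Cα (condensation with syncarpic acid).
- The C5–CHO bond goes back to (−)-β-caryophyllene and formaldehyde through an ene reaction that moves C4=C5 to C4=C14.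
- Ring order: the cyclobutane and nine-membered ring arrive with β-caryophyllene and the trione ring with syncarpic acid; the dihydropyran is the only ring made, in the last step.

Key step: step 3

Remark: caryophyllane numbering is used (C1/C9 cyclobutane fusion, C4 bears C14, C8 bears C15). C1 and C9 of the target have the configuration of natural (−)-β-caryophyllene, and C4/C5 correspond to syn addition on the face of C4=C5 from which natural caryophyllene oxide arises.

**Step 1**
Reactants: 1 (−)-β-caryophyllene; 2 formaldehyde (as paraformaldehyde)
Product: 3 [(1R,5R,9S)-caryophylla-4(14),8(15)-dien-5-yl]methanol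
Conditions: (CH2O)n (1.1 equiv), Me2AlCl (1.5 equiv), CH2Cl2, −78 → 0 °C; cold 1 M HCl quench
Reagents that add atoms: none
Why: Me2AlCl-promoted carbonyl-ene reaction of formaldehyde, in which the CH2 carbon should bond to C5 on the exposed outer face of the strained trans C4=C5 bond (the face that gives natural caryophyllene oxide, which sets C5) and the hydrogen should come from the freely rotating C14 methyl, because the ring C3–H bonds lie near the nodal plane of the trans-cycloalkene, a preference also seen in singlet-oxygen ene reactions of this alkene.

**Step 2**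
Reactants: 3 [(1R,5R,9S)-caryophylla-4(14),8(15)-dien-5-yl]methanol
Product: 4 (1R,5R,9S)-caryophylla-4(14),8(15)-diene-5-carbaldehyde
Conditions: Dess–Martin periodinane (1.3 equiv), pyridine (3 equiv), CH2Cl2, 0 °C; used at once without chromatography
Reagents that add atoms: none
Why: Dess–Martin oxidation of a primary alcohol is near-neutral and fast at 0 °C, so the β,γ-unsaturated aldehyde should form without enolisation at C5 or migration of C4=C14 into conjugation; no stereocentre is made.

**Step 3**
Reactants: 4 (1R,5R,9S)-caryophylla-4(14),8(15)-diene-5-carbaldehyde; 5 syncarpic acid (2,2,4,4-tetramethylcyclohexane-1,3,5-trione); 6 isobutyraldehyde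
Product: 8 2-{(1S)-1-[(1R,5S,9S)-caryophylla-4(14),8(15)-dien-5-yl]-3-methyl-2-oxobutyl}-3-hydroxy-4,4,6,6-tetramethylcyclohex-2-ene-1,5-dione, via alkylidene trione 7 (not isolated)
Conditions: 5 (1.0 equiv), L-proline (10 mol %), 4 Å MS, CH2Cl2, 0 °C → rt until 4 is consumed; then 6 (5 equiv), 3-benzyl-5-(2-hydroxyethyl)-4-methylthiazolium chloride (20 mol %), i-Pr2NEt (1.2 equiv), THF, 0 °C → rt; aq. citric acid work-up
Reagents that add atoms: none
Why: Proposed new method: proline-catalysed Knoevenagel condensation of 4 with 5 gives the alkylidene trione 7 (C1'=Cα), and the Breslow intermediate from 6 and the thiazol-2-ylidene then adds through its acyl carbon to C1', the β carbon of this doubly carbonyl-activated acceptor, after which proton transfer and loss of the carbene leave the C1'–C2' ketone and the trione enol. The closest known reaction types are the one-flask Knoevenagel condensation/conjugate addition of cyclic 1,3-diones (three-component reductive alkylation) and the intermolecular Stetter reaction on alkylidene malonates, but their combination on an alkylidene trione is not established. No ring is closed. The one new stereocentre, C1', is controlled by the adjacent C5 centre: in the rotamer that keeps C5–H in the plane of the alkylidene (allylic strain) the nucleophile should approach anti to the larger C4 arm, which corresponds to the (1'S) configuration, and since C1'–H is alpha to the new ketone this centre can also be equilibrated. The step needs the acyl anion to add to C1' faster than the amine removes the doubly activated C5–H and faster than acyloin formation; the high electrophilicity of 7, the reversibility of acyloin formation, completion of the condensation before 6 is added (so that 6 finds no free 5), low temperature and a hindered amine are relied on for this. A full equivalent of amine is used because the product enol is acidic enough to protonate the carbene.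

**Step 4**
Reactants: 8 open-chain enol trione
Product: 9 Tomentodione R
Conditions: Tf2NH (10 mol %), CH2Cl2, −60 → −30 °C; Et3N quench
Reagents that add atoms: none
Why: Acid-catalysed intramolecular Markovnikov hydroalkoxylation (cycloetherification of an alkenyl 1,3-dione enol), in which protonation at C14 gives the tertiary C4 cation and the enol oxygen captures it in a six-membered (6-exo) closure through a chair-like transition state with both nine-ring bonds equatorial, which should set C4 with the C14 methyl anti to H-5 (trans fusion), while low temperature and catalytic acid are meant to keep C8=C15, the isobutyryl oxygen and furan-forming dehydration from competing.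

**Compound list**
1 | (−)-β-caryophyllene, (1R,4E,9S)-4,11,11-trimethyl-8-methylidenebicyclo[7.2.0]undec-4-ene | C/C1=C\CCC(=C)[C@H]2CC(C)(C)[C@@H]2CC1 | starting material
2 | formaldehyde (used as paraformaldehyde) | C=O | starting material
3 | [(1R,5R,9S)-caryophylla-4(14),8(15)-dien-5-yl]methanol (CH2OH on C5, C4=C14 and C8=C15 exocyclic) | C=C1CC[C@H](C(=C)CC[C@@H]2[C@@H]1CC2(C)C)CO | intermediate
4 | (1R,5R,9S)-caryophylla-4(14),8(15)-diene-5-carbaldehyde | C=C1CC[C@H](C(=C)CC[C@@H]2[C@@H]1CC2(C)C)C=O | intermediate
5 | syncarpic acid (2,2,4,4-tetramethylcyclohexane-1,3,5-trione) | CC1(C)C(=O)CC(=O)C(C)(C)C1=O | starting material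
6 | isobutyraldehyde (2-methylpropanal) | CC(C)C=O | starting material
7 | 6-{[(1R,5S,9S)-caryophylla-4(14),8(15)-dien-5-yl]methylidene}-2,2,4,4-tetramethylcyclohexane-1,3,5-trione (alkylidene trione, C1'=Cα) | C=C1CC[C@H](C(=C)CC[C@@H]2[C@@H]1CC2(C)C)C=C3C(=O)C(C)(C)C(=O)C(C)(C)C3=O | intermediate
8 | 2-{(1S)-1-[(1R,5S,9S)-caryophylla-4(14),8(15)-dien-5-yl]-3-methyl-2-oxobutyl}-3-hydroxy-4,4,6,6-tetramethylcyclohex-2-ene-1,5-dione (open-chain enol trione, isobutyryl on C1') | C=C1CC[C@H](C(=C)CC[C@@H]2[C@@H]1CC2(C)C)[C@H](C(=O)C(C)C)C3=C(O)C(C)(C)C(=O)C(C)(C)C3=O | intermediate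
9 | Tomentodione R (caryophyllane numbering 1R,4R,5S,9S,1'S; trans-fused dihydropyran O–C4–C5–C1'–Cα=C(O), isobutyryl on C1', C8=C15 methylene) | C=C1CC[C@H]2[C@H](C(=O)C(C)C)C3=C(O[C@]2(C)CC[C@@H]2[C@@H]1CC2(C)C)C(C)(C)C(=O)C(C)(C)C3=O | target

**Total step count:** 4
**Longest linear sequence:** 4 steps (from 1)

**Steps most likely to fail**

Step 3 (proposed new method). The crowded Breslow intermediate may add too slowly to C1', so that the amine removes the C5 proton of the alkylidene trione instead; this would scramble C5 or move the alkene into conjugation. Acyloin formation may also consume the donor. Fallback with known chemistry, setting out from 4: condense 4 with 5 as above to 7, then add the nitronate of 2-methyl-1-nitropropane (cat. Et3N, CH2Cl2, 0 °C) as the acyl anion equivalent. This Michael addition should give the nitro enol trione F1. A reductive Nef reaction (NaOMe, MeOH; then aq. TiCl3, NH4OAc) turns the CH–NO2 carbon into the C2' ketone, and the route is rejoined at 8.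

Step 4. Protonation may not discriminate between C4=C14 and C8=C15, leading to alkene migration or transannular cyclisation. The C4 cation may also be taken by the isobutyryl oxygen, or ring closure may occur on the wrong face of C4. Fallback from 8: iodoetherification (NIS, CH2Cl2, −40 °C), in which reversible iodonium formation is funnelled by the enol oxygen at C4=C14 only, should give the 14-iodo ether F2. Radical deiodination (Bu3SnH, cat. AIBN, toluene, 80 °C) then gives 9.

Step 1. The formaldehyde–Lewis acid complex may attack the exocyclic C8=C15 bond, take the hydrogen from C3 instead of C14, or trigger cationic rearrangement of the ring. Fallback from 1: an uncatalysed thermal ene reaction with ethyl glyoxylate (toluene, 110 °C, sealed tube) should give the α-hydroxy ester F3. LiAlH4 (THF, 0 °C) reduces it to the 1,2-diol F4, and NaIO4 (THF/pH 7 buffer, 0 °C) cleaves the diol to the aldehyde, rejoining the route at 4.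

**Further compounds**
F1 | step 3 | 2-{(1S)-1-[(1R,5S,9S)-caryophylla-4(14),8(15)-dien-5-yl]-3-methyl-2-nitrobutyl}-3-hydroxy-4,4,6,6-tetramethylcyclohex-2-ene-1,5-dione (nitro enol trione, C2' epimers) | C=C1CC[C@H](C(=C)CC[C@@H]2[C@@H]1CC2(C)C)[C@H](C(C(C)C)[N+](=O)[O-])C3=C(O)C(C)(C)C(=O)C(C)(C)C3=O
F2 | step 4 | 14-iodo-Tomentodione R (CH2I in place of the C14 methyl on C4) | C=C1CC[C@H]2[C@H](C(=O)C(C)C)C3=C(O[C@]2(CI)CC[C@@H]2[C@@H]1CC2(C)C)C(C)(C)C(=O)C(C)(C)C3=O
F3 | step 1 | ethyl 2-[(1R,5R,9S)-caryophylla-4(14),8(15)-dien-5-yl]-2-hydroxyacetate (carbinol epimers) | C=C1CC[C@H](C(=C)CC[C@@H]2[C@@H]1CC2(C)C)C(O)C(=O)OCC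
F4 | step 1 | 1-[(1R,5R,9S)-caryophylla-4(14),8(15)-dien-5-yl]ethane-1,2-diol (carbinol epimers) | C=C1CC[C@H](C(=C)CC[C@@H]2[C@@H]1CC2(C)C)C(O)CO
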